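A closed, stirred vessel holds solid substrate and reagent, and I follow this flask, maple so far, to 20 h, beside the earlier birch run.

| setting | maple | birch | flask |
|---|---|---|---|
| solid substrate | 0.045 M | 0.022 M | 0.045 M |
| reagent | 0.045 M | 0.045 M | 0.0450 M |
| remark | the very flask that is asked about, followed so far | run made earlier |  |
| time |  |  | 20 h |

- maple (time / h: target / %, solid product / %): 0.667: 12.6, 0; 1.00: 18.1, 4.2; 2.00: 37.0, 18.7; 3.00: 46.5, 32.3; 5.00: 56.1, 38.9; 8.00: 52.8, 37.3
- birch (time / h: target / %, solid product / %): 3.00: 57.1, 28.6; 6.00: 50.7, 20.8; 10.0: 44.4, 14.8; 12.0: 44.2, 12.5; 15.0: 43.1, 11.4; 20.0: 40.5, 9.5

(readings scatter by 1 percentage point)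

- target and solid product together at 20 h, in percent of the solid substrate charged
- concentration of dissolved substrate in solution at 20 h, in percent of saturation

- amounts and yields of target count solid product too
- given per volume of solution although it is solid: solid substrate, solid product
- at the start none of the solid substrate is in solution
- dissolved substrate means what is dissolved; the solid is not counted in it

Target counts solid product too, so target minus solid product is dissolved target: 0.00682 M in birch's last reading and 0.00698 M in maple's. I fold this level into one number, φ = 15.2%, the solution share: the dissolved level over the charge of solid substrate. It tells what part of the charge the solution holds as target while solid product stands. From 3.00 h to 20.0 h, birch's target readings fall by 0.535 of its level. I assume a loss drawn from solution costs the same moles in both flasks, so maple should fall by that fraction of φ from its peak reading, to 48.0%.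

One number is not enough, because φ is silent on dissolved substrate. The highest target readings of maple and birch, 56.1% and 57.1%, nearly match although birch has twice the reagent per solid substrate. So I take solid substrate as the limiting reagent and expect dissolved substrate near zero at 20 h.

The forecast gives 48% and 70%: “Unreacted substrate would then linger and dissolve towards saturation”.

The flask gives 49.0% and 0%.

    2 dissolved substrate → side product (k = 0.0315 /M/s)
    dissolved substrate + reagent → target (k = 0.0161 /M/s)
    target ⇌ isomer of the product (K = 1.00, k = 4.94 × 10⁻⁵ /s)
    solid product ⇌ target, rate k4*(cs4 - [target]) while solid is left; crystals form when [target] > cs4 (solubility = 7.00 mM, k = 0.0257 /s)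
    solid substrate ⇌ dissolved substrate, rate k5*(cs5 - [dissolved substrate]) while solid is left; crystals form when [dissolved substrate] > cs5 (solubility = 5.20 mM, k = 0.00495 /s)

At 20.0 h this flask holds solid substrate at 0% and dissolved substrate at 0%, with 36% of its reagent left. Its isomer of the product stands at 15.1%, level with φ as read. The same flask with 0.076 M of solid substrate has a smaller share, φ = 8.97%, and at 20.0 h it gives 43.8% of target and solid product together and 8.93% of isomer of the product.

(All runs are simulated for substances that don't exist.)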